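The slowness is what I read first: after 30 min the earlier runs stand at 18% to 29% of the Z charged.

| flask | Z | L | J | G | remark | time |
|---|---|---|---|---|---|---|
| dusk | 0.20 M | 19 mM (held) | 10 mM | 4.1 mM | run made earlier |  |
| winter | 0.80 M | 19 mM (held) | 10 mM | 4.1 mM | run made earlier |  |
| autumn | 0.40 M | 19 mM (held) | 10 mM | 6.1 mM | run made earlier |  |
| flask | 0.40 M | 19 mM (held) | 10 mM | 4.1 mM |  | 30 min |

- dusk (time / min: X / %): 2.50: 1; 4.00: 7; 6.00: 8; 8.00: 3; 12.0: 12; 20.0: 18; 30.0: 29
- winter (time / min: X / %): 1.50: 5; 5.00: 3; 8.00: 7; 12.0: 6; 20.0: 16; 25.0: 19; 30.0: 19
- autumn (time / min: X / %): 2.50: 1; 8.00: 8; 15.0: 12; 20.0: 16; 30.0: 18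

(readings scatter by 2 percentage points)

- amount of X at 30 min, in percent of the Z charged
- the change that raises the amount of X at 30 min, in percent of the Z charged most ("none" if none brings more than 2 percentage points) (ash / alder / maple / none)
- amount of X at 30 min, in percent of the Z charged, after ash

- ash: doubling the amount of J, all else as stated
- alder: doubling the saturation concentration of L, all else as stated
- maple: doubling the transfer coefficient of L, all else as stated

- the numbers in the tables scatter by 2 percentage points (one standard deviation)
- at the start none of L is in solution

Dusk's 29% is my bound from above, since the percentage falls as Z rises. Autumn's 18% is my bound from below, with the flask's Z but more G. To tighten the top, I suppose that each G takes one J for good, as in an active-site titration by an irreversible inhibitor. The working catalyst W is then the J charged minus the G charged, 5.90 mM in the flask against 3.90 mM in autumn. If the logarithm of the unreacted Z scales with W, autumn gives 25.9% for the flask.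

Going round once more from below, the midpoint of dusk and winter gives 24.0%, so I commit to 24.9%. With ash, W becomes 15.9 mM, and the same scaling gives my ceiling, 55.5%.

The forecast says 24%, ash and 42%, reading that “G appears to inhibit, perhaps by tying up J”. Its first number stands on my lower edge.

The flask gives 23.8%, just under that edge. Ash gains the most, 20 percentage points, and gives 44.3%, below my ceiling.

    L ⇌ E, rate k1*(csat - [E]) (kL = 0.770 min⁻¹)
    Z + E + J → J + X (k = 140 M⁻² min⁻¹)
    E + J ⇌ D, settled at all times (K = 20.0 M⁻¹)
    J + G → Q (k = 2400 M⁻¹ min⁻¹)

The half-life of J against G at the charged amounts is 0.070 min, far shorter than the 14.7 min by which half of the X of the flask is made. By 3.00 min, G stands at 0% of its charge and Q holds 41.0% of the catalyst, while J and D together hold 59.0%, which is W as a share of the charge, 59.0%. In a neighbour flask, the same but with 0.0070 M of G, W is 3.00 mM. Scaling from the flask gives 12.9%, and the neighbour flask gives 14.0%.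

The data were generated by integration for an exercise; scatter was added.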